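**Plan**
Ring atoms are called O1, C2 (C=O), C3 (=CH2), C4 (CO2H) and C5 (side chain), which are oxolane locants 1, 5, 4, 3 and 2 in the names below. The ring hides a 2-methylidenesuccinic (itaconic) acid, C2 on one side and the C4 carboxyl on the other, and its C4 carries the oxygen-bearing C5, a former aldehyde carbon.
The retrosynthesis first masks the C4 acid as a tert-butyl ester, then cuts O1–C2 and C4–C5 together, leaving 14-oxotetradecyl acetate and a mixed methyl/tert-butyl 2-(bromomethyl)fumarate.
Forward, the aldehyde comes from 1,14-tetradecanediol (2 steps) and the bromide from trimethyl phosphonoacetate and tert-butyl bromoacetate (4 steps). One chromium-catalysed allylation joins the chain to the C4 unit and the only ring closes in the same flask.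
The tert-butyl ester is chosen so that CF3CO2H frees the acid at the end without the acetate ever being removed.
Both stereocentres arise in the allylation: C5 (R) from the chiral ligand on chromium (Si-face addition), C4 (S) from the anti-selective chair transition state. Neither is touched afterwards.

Key step: step 7

Assumption: L = (S,S)-3,6-diphenyl-1,8-bis(4-isopropyl-4,5-dihydro-1,3-oxazol-2-yl)-9H-carbazole is taken to direct addition to the Si face of an unbranched aldehyde; should a test reaction show the opposite sense, its (R,R) form is used with nothing else changed.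

**Step 1**
Reactants: 1 1,14-tetradecanediol
Product: 2 14-hydroxytetradecyl acetate
Conditions: Ac2O (1.0 equiv), pyridine (1.2 equiv), THF, 0 °C to rt; recovered diol recycled
Reagents that add atoms: acetic anhydride CC(=O)OC(C)=O
Why: Statistical monoacylation of a symmetric primary diol whose remote hydroxyls react independently; monoacetate, diacetate and diol differ enough in polarity to be separated, and the diol is returned to the step.

**Step 2**
Reactants: 2 14-hydroxytetradecyl acetate
Product: 3 14-oxotetradecyl acetate
Conditions: PhI(OAc)2 (1.1 equiv), 2,2,6,6-tetramethylpiperidin-1-oxyl (10 mol %), CH2Cl2, rt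
Reagents that add atoms: none
Why: Oxoammonium-mediated (nitroxyl-catalysed) oxidation of a primary alcohol stops at the aldehyde in the absence of water and leaves the acetate untouched.

**Step 3**
Reactants: 4 trimethyl phosphonoacetate; 5 tert-butyl bromoacetate
Product: 6 4-tert-butyl 1-methyl 2-(dimethoxyphosphoryl)butanedioate (racemic)
Conditions: NaH (1.0 equiv), THF, 0 °C; then 5 (0.9 equiv), 0 °C to rt
Reagents that add atoms: none
Why: SN2 C-alkylation of the sodium phosphonoacetate carbanion by an α-bromo ester, the phosphonate being kept in slight excess to hold back double alkylation.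

**Step 4**
Reactants: 6 4-tert-butyl 1-methyl 2-(dimethoxyphosphoryl)butanedioate
Product: 7 4-tert-butyl 1-methyl 2-methylidenebutanedioate (mixed itaconate)
Conditions: 37% aq. HCHO, K2CO3 (2 equiv), H2O/THF, rt
Reagents that add atoms: formaldehyde C=O
Why: Horner–Wadsworth–Emmons methylenation under mild carbonate conditions that spare both esters; it places the methyl ester on the alkene carbon and the tert-butyl ester on the CH2 arm without ambiguity.

**Step 5**
Reactants: 7 4-tert-butyl 1-methyl 2-methylidenebutanedioate
Product: 8 4-tert-butyl 1-methyl 2-bromo-2-(bromomethyl)butanedioate (racemic)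
Conditions: Br2 (1.05 equiv), CH2Cl2, rt, ambient light
Reagents that add atoms: bromine BrBr
Why: Addition of bromine across the 1,1-disubstituted alkene, the known first stage of the bromination–dehydrobromination of itaconate diesters, under neutral conditions that the tert-butyl ester should tolerate.

**Step 6**
Reactants: 8 4-tert-butyl 1-methyl 2-bromo-2-(bromomethyl)butanedioate
Product: 9 4-tert-butyl 1-methyl (2Z)-2-(bromomethyl)but-2-enedioate (ester groups trans; fumarate geometry)
Conditions: Et3N (1.0 equiv), Et2O, 0 °C to rt
Reagents that add atoms: none
Why: E1cB-type dehydrobromination in which the C–H next to the tert-butyl ester is removed and the tertiary bromide leaves, giving the conjugated diester with the primary allylic bromide intact and the two esters in the more stable trans arrangement.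

**Step 7**
Reactants: 3 14-oxotetradecyl acetate; 9 4-tert-butyl 1-methyl (2Z)-2-(bromomethyl)but-2-enedioate
Product: 12 tert-butyl (2R,3S)-2-(13-acetoxytridecyl)-4-methylidene-5-oxooxolane-3-carboxylate, via trimethylsilyl ether 10 (not isolated), via hydroxy diester 11 (not isolated)
Conditions: CrCl2 (10 mol %), L (12 mol %), Mn powder (2 equiv), iPr2NEt (30 mol %), Me3SiCl (1.5 equiv), 9 (1.5 equiv, added slowly), THF, rt; then 1 M aq. HCl, rt
Reagents that add atoms: none
Why: Proposed new method: divalent chromium, regenerated by Mn, reduces the allylic C–Br bond of 9 to an allylchromium species (trivalent chromium) that is at the same time the metal dienolate of the itaconate, and this adds to the aldehyde through its ester-bearing γ-carbon in a closed six-membered chair, so that C4–C5 forms and the double bond moves to C3=CH2 before Me3SiCl takes the alkoxide off chromium as silyl ether 10. The closest known reaction type is the catalytic asymmetric Nozaki–Hiyama–Kishi 2-(alkoxycarbonyl)allylation of aldehydes with 2-(bromomethyl)acrylates followed by lactonisation, alongside racemic zinc and indium Barbier additions of 2-(bromomethyl)fumarates; what is new is the γ-ester-substituted bromide on the chiral chromium catalyst. The only ring closes in the acidic work-up, where 10 is desilylated to 11 and the C5 hydroxyl displaces methoxide from the acrylate ester by 5-exo-trig acyl substitution (O1–C2), attack on the tert-butyl ester being excluded because it would give a four-membered ring. C5 (R) is set by the tridentate ligand on chromium, which leaves the Si face of the aldehyde open, and C4 (S) by the chair, in which the allylchromium, free to change geometry by 1,3-metal shift through its C- and O-bound enolate forms, reacts with the bulky tert-butyl ester equatorial to give the anti adduct and thus the 4,5-trans lactone. The step needs γ- rather than α-attack, anti selectivity and reaction at the aldehyde alone, which the closed transition state, the size of the tert-butyl ester and the inertness of the three ester groups to allylchromium should secure.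

**Step 8**
Reactants: 12 tert-butyl (2R,3S)-2-(13-acetoxytridecyl)-4-methylidene-5-oxooxolane-3-carboxylate
Product: 13 (2R,3S)-2-(13-acetoxytridecyl)-4-methylidene-5-oxooxolane-3-carboxylic acid
Conditions: CF3CO2H/CH2Cl2 (1:4), 0 °C to rt
Reagents that add atoms: none
Why: Acidolysis of the tert-butyl ester through the tert-butyl cation (loss of 2-methylpropene) frees the C4 acid, while the primary acetate, the lactone, the exocyclic alkene and both stereocentres are not acid-labile at room temperature and should stay as they are.

**Compound list**
1 | 1,14-tetradecanediol | OCCCCCCCCCCCCCCO | starting material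
2 | 14-hydroxytetradecyl acetate | CC(=O)OCCCCCCCCCCCCCCO | intermediate
3 | 14-oxotetradecyl acetate | CC(=O)OCCCCCCCCCCCCCC=O | intermediate
4 | trimethyl phosphonoacetate (methyl 2-(dimethoxyphosphoryl)acetate) | COC(=O)CP(=O)(OC)OC | starting material
5 | tert-butyl bromoacetate | CC(C)(C)OC(=O)CBr | starting material
6 | 4-tert-butyl 1-methyl 2-(dimethoxyphosphoryl)butanedioate (racemic) | COC(=O)C(CC(=O)OC(C)(C)C)P(=O)(OC)OC | intermediate
7 | 4-tert-butyl 1-methyl 2-methylidenebutanedioate | C=C(CC(=O)OC(C)(C)C)C(=O)OC | intermediate
8 | 4-tert-butyl 1-methyl 2-bromo-2-(bromomethyl)butanedioate (racemic) | COC(=O)C(Br)(CBr)CC(=O)OC(C)(C)C | intermediate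
9 | 4-tert-butyl 1-methyl (2Z)-2-(bromomethyl)but-2-enedioate (esters trans; Z only because CH2Br outranks CO2Me) | CC(C)(C)OC(=O)/C=C(\CBr)C(=O)OC | intermediate
10 | 4-tert-butyl 1-methyl (3S)-3-[(1R)-14-acetoxy-1-(trimethylsilyloxy)tetradecyl]-2-methylidenebutanedioate | C=C(C(=O)OC)[C@H](C(=O)OC(C)(C)C)[C@H](O[Si](C)(C)C)CCCCCCCCCCCCCOC(C)=O | intermediate (not isolated)
11 | 4-tert-butyl 1-methyl (3S)-3-[(1R)-14-acetoxy-1-hydroxytetradecyl]-2-methylidenebutanedioate | C=C(C(=O)OC)[C@H](C(=O)OC(C)(C)C)[C@H](O)CCCCCCCCCCCCCOC(C)=O | intermediate (not isolated)
12 | tert-butyl (2R,3S)-2-(13-acetoxytridecyl)-4-methylidene-5-oxooxolane-3-carboxylate (4,5-trans in ring numbering) | C=C1C(=O)O[C@H](CCCCCCCCCCCCCOC(C)=O)[C@H]1C(=O)OC(C)(C)C | intermediate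
13 | (2R,3S)-2-(13-acetoxytridecyl)-4-methylidene-5-oxooxolane-3-carboxylic acid | C=C1C(=O)O[C@H](CCCCCCCCCCCCCOC(C)=O)[C@H]1C(=O)O | target

**Step count and risks**
Total steps: 8. Longest linear sequence: 6 steps (steps 3 to 8, from trimethyl phosphonoacetate); the aldehyde arm needs 2 steps before the convergence in step 7.

Steps most likely to fail:

1. Step 7. The ester-substituted allylchromium may change geometry too slowly, so that the geometry of the bromide is carried into the chair and the syn adduct (4,5-cis lactone) results. The bulkier, less nucleophilic dienolate may also be discriminated poorly by the ligand (low facial selectivity), or manganese may reduce the activated bromide without chromium and give racemic adduct or reductive dimer.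
Fallback, known chemistry in which C4–C5 is made by an auxiliary-controlled aldol reaction and the methylidene group is added afterwards; it sets out from aldehyde 3 and returns at target 13. (S)-4-Benzyl-1,3-oxazolidin-2-one is N-acylated with methyl 4-chloro-4-oxobutanoate (n-BuLi, THF, −78 °C) to methyl 4-[(4S)-4-benzyl-2-oxo-1,3-oxazolidin-3-yl]-4-oxobutanoate F1. Its boron enolate (Bu2BOTf, iPr2NEt, CH2Cl2, −78 to 0 °C) adds to 3 in an Evans syn-aldol reaction and the aldolate closes onto the methyl ester, which should give the trans lactone imide (4S)-4-benzyl-3-{[(2R,3S)-2-(13-acetoxytridecyl)-5-oxooxolan-3-yl]carbonyl}-1,3-oxazolidin-2-one F2. LiOH/H2O2 (THF/H2O, 0 °C to rt, then acidification) removes the auxiliary and the acetate and leaves (2R,3S)-2-(13-hydroxytridecyl)-5-oxooxolane-3-carboxylic acid F3. Methyl magnesium carbonate MeOMgOCO2Me (DMF, 130 °C) carboxylates the lactone α-carbon to (2R,3S)-2-(13-hydroxytridecyl)-5-oxooxolane-3,4-dicarboxylic acid F4, which is not purified. Aqueous formaldehyde and N-methylaniline (NaOAc, AcOH, rt) then bring about Mannich condensation and decarboxylative elimination to (2R,3S)-2-(13-hydroxytridecyl)-4-methylidene-5-oxooxolane-3-carboxylic acid F5. Acetylation of the primary hydroxyl (Ac2O, Sc(OTf)3 1 mol %, MeCN, 0 °C, then water to hydrolyse the mixed anhydride) gives 13.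

2. Step 5. Ionic addition of bromine to the electron-poor alkene is slow, and HBr formed by competing substitution may strip the tert-butyl ester before addition is complete.
Fallback, radical allylic bromination in place of addition–elimination; it sets out from itaconate 7 and returns at bromide 9, so that steps 5 and 6 are both bypassed. Catalytic 1,8-diazabicyclo[5.4.0]undec-7-ene (CH2Cl2, rt) moves the double bond into conjugation with both esters to give 4-tert-butyl 1-methyl (2E)-2-methylbut-2-enedioate F6; any Z isomer is carried along, since both give the same allylic radical. Wohl–Ziegler bromination of the vinylic methyl group (N-bromosuccinimide, azobisisobutyronitrile cat., PhCF3, reflux) should give 9.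

3. Step 1. Over-acetylation, the two hydroxyls being equally reactive, sends much of the material to diacetate or leaves it as diol, and the throughput is low.
Fallback, desymmetrisation by selective monobromination with the acetate then entering as a nucleophile; it sets out from diol 1 and returns at monoacetate 2. 48% aq. HBr in toluene at reflux converts one hydroxyl into the bromide to give 14-bromotetradecan-1-ol F7, and KOAc in DMF at 80 °C displaces the bromide (SN2) to give 2.

**Further compounds**
F1 | step 7 | methyl 4-[(4S)-4-benzyl-2-oxo-1,3-oxazolidin-3-yl]-4-oxobutanoate | COC(=O)CCC(=O)N1[C@@H](Cc2ccccc2)COC1=O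
F2 | step 7 | (4S)-4-benzyl-3-{[(2R,3S)-2-(13-acetoxytridecyl)-5-oxooxolan-3-yl]carbonyl}-1,3-oxazolidin-2-one | O=C1C[C@H](C(=O)N2[C@@H](Cc3ccccc3)COC2=O)[C@@H](CCCCCCCCCCCCCOC(C)=O)O1
F3 | step 7 | (2R,3S)-2-(13-hydroxytridecyl)-5-oxooxolane-3-carboxylic acid | O=C1C[C@H](C(=O)O)[C@@H](CCCCCCCCCCCCCO)O1
F4 | step 7 | (2R,3S)-2-(13-hydroxytridecyl)-5-oxooxolane-3,4-dicarboxylic acid (C4 epimers, not purified) | O=C1C(C(=O)O)[C@H](C(=O)O)[C@@H](CCCCCCCCCCCCCO)O1
F5 | step 7 | (2R,3S)-2-(13-hydroxytridecyl)-4-methylidene-5-oxooxolane-3-carboxylic acid | C=C1C(=O)O[C@H](CCCCCCCCCCCCCO)[C@H]1C(=O)O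
F6 | step 5 | 4-tert-butyl 1-methyl (2E)-2-methylbut-2-enedioate | CC(C)(C)OC(=O)/C=C(\C)C(=O)OC
F7 | step 1 | 14-bromotetradecan-1-ol | OCCCCCCCCCCCCCCBr
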